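**Retrosynthetic overview**
- Target: (2R,3R)-trans-3-O-methyl-dihydroflavonol. The last disconnection is hydrogenolysis of two diphenylmethylene catechol ketals (5,6-O on ring A; 2',3'-O on ring B); both aromatic rings are bought.
- Enabling feature: C3 of the pyranone is an oxygen-bearing carbon between the enolisable C4 ketone and C2. C2 carries the ring oxygen O1 and the B-ring aryl, so it is a benzylic, O-substituted, radical-stabilised carbon. The C2–C3 bond is therefore the retron of an acetal [1,2]-Wittig shift.
- Moving the C3 oxygen into the ring between C2 and C3 gives a seven-membered 2-aryl-4H-1,3-benzodioxepin-5-one (a cyclic aryl/alkyl acetal). Its ketone enolate contracts 7 → 6, pushing that oxygen out onto C3, where it is methylated in the same pot.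
- The acetal comes from α-hydroxy ketone 6 (from 3,4,5-trimethoxyphenol) and aldehyde 8. Its single stereocentre is set by asymmetric acetalization and relayed to C2; C3 is then equilibrated to trans.
- Ring order: aromatic rings A and B (commercial) → two dioxole protecting rings → seven-membered acetal ring → six-membered pyranone ring C by contraction.

Key step: step 7

Assumption: compounds 1, 2 and 7 are catalogue chemicals. Flavanone numbering (O1, C2, C3, C4, C4a–C8a, primed B ring) is used for the target, and benzodioxepinone numbering (O1, C2, O3, C4, C5, C5a–C9a) for the seven-membered precursor.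

**Route**

Step 1
Reactants: 1 3,4,5-trimethoxyphenol; 2 acetoxyacetyl chloride
Product: 3 2-(6-hydroxy-2,3,4-trimethoxyphenyl)-2-oxoethyl acetate
Conditions: BF3·OEt2 (as reaction medium), rt → 70 °C; aqueous work-up
Reagents that add atoms: none
Why: Friedel–Crafts ortho-acylation of a phenol in BF3·OEt2 should give one regioisomer, because the two ortho positions are equivalent and the para position is blocked.

Step 2
Reactants: 3 2-(6-hydroxy-2,3,4-trimethoxyphenyl)-2-oxoethyl acetate
Product: 4 2-oxo-2-(2,3,6-trihydroxy-4-methoxyphenyl)ethyl acetate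
Conditions: BCl3 (excess), CH2Cl2, –78 °C → rt, argon; aqueous work-up
Reagents that add atoms: none
Why: Chelation-directed Lewis-acid ether cleavage should remove the methoxy group ortho to the ketone and then its neighbour via the aryloxyboron species, leaving the methoxy para to the carbonyl, as in the BCl3 conversion of 2,3,4-trimethoxybenzaldehyde into 2,3-dihydroxy-4-methoxybenzaldehyde.

Step 3
Reactants: 4 2-oxo-2-(2,3,6-trihydroxy-4-methoxyphenyl)ethyl acetate
Product: 5 2-(5-hydroxy-7-methoxy-2,2-diphenyl-1,3-benzodioxol-4-yl)-2-oxoethyl acetate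
Conditions: Ph2CCl2, Ph2O, 160–175 °C, argon
Reagents that add atoms: dichlorodiphenylmethane ClC(Cl)(c1ccccc1)c1ccccc1
Why: Catechol ketalization with a gem-dichloride can close a five-membered ring only across the vicinal 2,3-diol, so the isolated 6-OH (hydrogen-bonded to the ketone) should stay free.

Step 4
Reactants: 5 2-(5-hydroxy-7-methoxy-2,2-diphenyl-1,3-benzodioxol-4-yl)-2-oxoethyl acetate
Product: 6 2-hydroxy-1-(5-hydroxy-7-methoxy-2,2-diphenyl-1,3-benzodioxol-4-yl)ethan-1-one
Conditions: K2CO3 (cat.), MeOH, 0 °C, argon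
Reagents that add atoms: none
Why: Zemplén-type transesterification should remove the primary acetate without touching the ketal or the aryl methyl ether.

Step 5
Reactants: 7 2,3-dihydroxy-4-methoxybenzaldehyde
Product: 8 7-methoxy-2,2-diphenyl-1,3-benzodioxole-4-carbaldehyde
Conditions: Ph2CCl2, Ph2O, 175 °C
Reagents that add atoms: dichlorodiphenylmethane ClC(Cl)(c1ccccc1)c1ccccc1
Why: The same gem-dichloride catechol ketalization should tie back the 2,3-diol as a base-stable, hydrogenolysable dioxole that keeps the ortho oxygen away from the aldehyde carbon.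

Step 6
Reactants: 6 2-hydroxy-1-(5-hydroxy-7-methoxy-2,2-diphenyl-1,3-benzodioxol-4-yl)ethan-1-one; 8 7-methoxy-2,2-diphenyl-1,3-benzodioxole-4-carbaldehyde
Product: 9 (2R)-8-methoxy-2-(7-methoxy-2,2-diphenyl-1,3-benzodioxol-4-yl)-6,7-(diphenylmethylenedioxy)-4H-1,3-benzodioxepin-5-one
Conditions: confined chiral imidodiphosphoric acid (5 mol%, the antipode that gives the R acetal), 5 Å MS, toluene, –20 °C; Et3N quench, chromatography on Et3N-deactivated silica
Reagents that add atoms: none
Why: Proposed new method: the confined chiral acid should turn the aldehyde and the primary hydroxyl of 6 into a hemiacetal, ionise it to an oxocarbenium ion paired with the chiral anion, and let the tethered phenol close the ring (7-endo-trig at the C=O+ bond) on one face under kinetic control, which sets the acetal stereocentre; the closest known reaction type is the imidodiphosphoric-acid-catalysed asymmetric acetalization of aldehydes with unsymmetrical aliphatic 1,3-diols to six-membered O,O-acetals with a stereogenic acetal carbon, not yet shown for a phenol/primary-alcohol pair or a seven-membered ring.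

Step 7
Reactants: 9 (2R)-8-methoxy-2-(7-methoxy-2,2-diphenyl-1,3-benzodioxol-4-yl)-6,7-(diphenylmethylenedioxy)-4H-1,3-benzodioxepin-5-one
Product: 12 (2R,3S)-3,7-dimethoxy-2-(7-methoxy-2,2-diphenyl-1,3-benzodioxol-4-yl)-5,6-(diphenylmethylenedioxy)chroman-4-one, via potassium enolate 10 (not isolated), via potassium 3-alkoxide 11 (not isolated)
Conditions: KHMDS (1.05 equiv), THF, –78 °C → rt, argon; then MeI, DMPU, 0 °C → rt
Reagents that add atoms: iodomethane CI
Why: Proposed new method: deprotonation at C4 gives enolate 10, whose O3–C2 bond should be weak because homolysis yields a benzylic, aryloxy-substituted C2 radical and a semidione (1,2-dicarbonyl) radical anion, and in-cage recombination at C4 is an enolate acetal [1,2]-Wittig rearrangement that contracts the ring from seven to six atoms (old C4 becomes C3, old C5 becomes C4). The closest known reaction types are the acetal [1,2]-Wittig rearrangement of lithiated O-glycosides to C-glycosides, [1,2]-Wittig shifts of α-alkoxy ester and ketone enolates, and ring-contracting [1,2]-Wittig rearrangements of cyclic allylic ethers. The pyranone ring is closed by this 1,2-shift itself (radical recombination forming C2–C3), not by an external cyclisation, with the tether O1–C9a–C5a holding the two centres together. C2 is controlled by retention at the migrating carbon (chirality transfer from the acetal centre of 9); C3 is set under kinetic least-motion control and should be mainly 2,3-cis, because O3 sits cis to the aryl carbon on the enolate and ends pseudo-axial while the B-ring stays pseudo-equatorial, and any trans isomer formed is already 13. The step needs recombination at C4 rather than at C5 or O5, which the unhindered CH terminus of the semidione and the formation of a conjugated aryl ketone should secure, and it needs O-methylation of alkoxide 11, which is the only nucleophile left when MeI is added.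

Step 8
Reactants: 12 (2R,3S)-3,7-dimethoxy-2-(7-methoxy-2,2-diphenyl-1,3-benzodioxol-4-yl)-5,6-(diphenylmethylenedioxy)chroman-4-one
Product: 13 (2R,3R)-3,7-dimethoxy-2-(7-methoxy-2,2-diphenyl-1,3-benzodioxol-4-yl)-5,6-(diphenylmethylenedioxy)chroman-4-one
Conditions: DBU (0.1 equiv), CH2Cl2, 0 °C → rt
Reagents that add atoms: none
Why: Base-catalysed epimerisation of the α-alkoxy ketone centre via its enolate should give the thermodynamic 2,3-trans (diequatorial) isomer, with C2 untouched because reprotonation is expected to outrun the stereoelectronically slow retro-oxa-Michael ring opening.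

Step 9
Reactants: 13 (2R,3R)-3,7-dimethoxy-2-(7-methoxy-2,2-diphenyl-1,3-benzodioxol-4-yl)-5,6-(diphenylmethylenedioxy)chroman-4-one
Product: 14 (2R,3R)-2-(2,3-dihydroxy-4-methoxyphenyl)-5,6-dihydroxy-3,7-dimethoxy-2,3-dihydro-4H-chromen-4-one
Conditions: H2 (1 atm), Pd(OH)2/C, THF–MeOH, rt, argon work-up
Reagents that add atoms: none
Why: Catalytic hydrogenolysis should cleave both diphenylmethylene ketals to the free catechols and diphenylmethane under neutral conditions that leave the methyl ethers, the ketone and both stereocentres unchanged.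

**Compound list**
1 | 3,4,5-trimethoxyphenol | COc1cc(O)cc(OC)c1OC | starting material
2 | acetoxyacetyl chloride | CC(=O)OCC(Cl)=O | starting material
3 | 2-(6-hydroxy-2,3,4-trimethoxyphenyl)-2-oxoethyl acetate | CC(=O)OCC(=O)c1c(O)cc(OC)c(OC)c1OC | intermediate
4 | 2-oxo-2-(2,3,6-trihydroxy-4-methoxyphenyl)ethyl acetate | CC(=O)OCC(=O)c1c(O)cc(OC)c(O)c1O | intermediate
5 | 2-(5-hydroxy-7-methoxy-2,2-diphenyl-1,3-benzodioxol-4-yl)-2-oxoethyl acetate | CC(=O)OCC(=O)c1c(O)cc(OC)c2OC(c3ccccc3)(c3ccccc3)Oc12 | intermediate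
6 | 2-hydroxy-1-(5-hydroxy-7-methoxy-2,2-diphenyl-1,3-benzodioxol-4-yl)ethan-1-one | OCC(=O)c1c(O)cc(OC)c2OC(c3ccccc3)(c3ccccc3)Oc12 | intermediate
7 | 2,3-dihydroxy-4-methoxybenzaldehyde | COc1ccc(C=O)c(O)c1O | starting material
8 | 7-methoxy-2,2-diphenyl-1,3-benzodioxole-4-carbaldehyde | COc1ccc(C=O)c2OC(c3ccccc3)(c3ccccc3)Oc12 | intermediate
9 | (2R)-8-methoxy-2-(7-methoxy-2,2-diphenyl-1,3-benzodioxol-4-yl)-6,7-(diphenylmethylenedioxy)-4H-1,3-benzodioxepin-5-one | O=C1CO[C@@H](c2ccc(OC)c3OC(c4ccccc4)(c4ccccc4)Oc23)Oc2cc(OC)c3OC(c4ccccc4)(c4ccccc4)Oc3c12 | intermediate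
10 | potassium enolate of 9 (C4=C5 enolate, not isolated) | [K+].[O-]C1=CO[C@@H](c2ccc(OC)c3OC(c4ccccc4)(c4ccccc4)Oc23)Oc2cc(OC)c3OC(c4ccccc4)(c4ccccc4)Oc3c12 | intermediate
11 | potassium (2R,3S)-7-methoxy-2-(7-methoxy-2,2-diphenyl-1,3-benzodioxol-4-yl)-5,6-(diphenylmethylenedioxy)-4-oxochroman-3-olate (not isolated) | COc1ccc([C@H]2Oc3cc(OC)c4OC(c5ccccc5)(c5ccccc5)Oc4c3C(=O)[C@H]2[O-])c2OC(c3ccccc3)(c3ccccc3)Oc12.[K+] | intermediate
12 | (2R,3S)-3,7-dimethoxy-2-(7-methoxy-2,2-diphenyl-1,3-benzodioxol-4-yl)-5,6-(diphenylmethylenedioxy)chroman-4-one (2,3-cis) | COc1ccc([C@H]2Oc3cc(OC)c4OC(c5ccccc5)(c5ccccc5)Oc4c3C(=O)[C@H]2OC)c2OC(c3ccccc3)(c3ccccc3)Oc12 | intermediate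
13 | (2R,3R)-3,7-dimethoxy-2-(7-methoxy-2,2-diphenyl-1,3-benzodioxol-4-yl)-5,6-(diphenylmethylenedioxy)chroman-4-one (2,3-trans) | COc1ccc([C@H]2Oc3cc(OC)c4OC(c5ccccc5)(c5ccccc5)Oc4c3C(=O)[C@@H]2OC)c2OC(c3ccccc3)(c3ccccc3)Oc12 | intermediate
14 | (2R,3R)-2-(2,3-dihydroxy-4-methoxyphenyl)-5,6-dihydroxy-3,7-dimethoxy-2,3-dihydro-4H-chromen-4-one | COc1ccc([C@H]2Oc3cc(OC)c(O)c(O)c3C(=O)[C@@H]2OC)c(O)c1O | target

**Step count and risks**
Total step count: 9. Longest linear sequence: 8 steps (steps 1–4 and 6–9, from 1 to 14); step 5 is a one-step side branch.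

Steps most likely to fail:

(i) Step 7 (proposed new method). The stabilised enolate may not homolyse at an accessible temperature, the radical pair may recombine at O5 or C5 instead of C4, or configuration at C2 may leak through rotation within the radical pair. The fallback uses known chemistry, sets out from 6 and 8 and rejoins at 13. A direct catalytic asymmetric aldol reaction of the α-hydroxy aryl ketone with the aldehyde (dinuclear zinc–ProPhenol-type catalyst, 4 Å MS, THF, syn-selective) should give (2R,3S)-2,3-dihydroxy-1-(5-hydroxy-7-methoxy-2,2-diphenyl-1,3-benzodioxol-4-yl)-3-(7-methoxy-2,2-diphenyl-1,3-benzodioxol-4-yl)propan-1-one F2. Mitsunobu cyclodehydration (PPh3, DIAD, THF), in which the phenol displaces the benzylic carbinol with inversion, should close the pyranone to (2R,3R)-3-hydroxy-7-methoxy-2-(7-methoxy-2,2-diphenyl-1,3-benzodioxol-4-yl)-5,6-(diphenylmethylenedioxy)chroman-4-one F3. Even if this closure runs through a benzylic cation, the fixed C3 centre should steer it to the trans isomer. Methylation with Ag2O/MeI then gives 13.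

(ii) Step 6 (proposed new method). Face discrimination in the seven-membered ring closure may be poor, the electron-rich acetal may racemise through acid-mediated re-ionisation, or oligomeric acetals may form. The fallback uses known chemistry, sets out from 6 and 8 and rejoins at 9. Conventional acetalization (PPTS, benzene, Dean–Stark) should give racemic 8-methoxy-2-(7-methoxy-2,2-diphenyl-1,3-benzodioxol-4-yl)-6,7-(diphenylmethylenedioxy)-4H-1,3-benzodioxepin-5-one F1. Preparative chiral SFC on a polysaccharide phase then delivers the R enantiomer 9.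

(iii) Step 8. Base-induced retro-oxa-Michael ring opening and reclosure may compete with C3 epimerisation and erode the C2 configuration. The fallback switches the stereochemical anchor from C2 to C3; it sets out from 6 and 8 and rejoins at 13. Step 6 is run with the antipodal catalyst to give the (2S)-acetal F4. The step 7 conditions then lead through its potassium enolate F5 and the potassium (2S,3R)-3-alkoxide F6 to the (2S,3R)-cis methyl ether F7. Mild Brønsted acid (CSA, CH2Cl2, rt) should then epimerise C2 by reversible ionisation of the benzylic C2–O1 bond, which the 2'- and 4'-alkoxy groups assist. With C3 (R) untouched, thermodynamic reclosure gives 13.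

**Further compounds**
F1 | step 6 | racemic 8-methoxy-2-(7-methoxy-2,2-diphenyl-1,3-benzodioxol-4-yl)-6,7-(diphenylmethylenedioxy)-4H-1,3-benzodioxepin-5-one | O=C1COC(c2ccc(OC)c3OC(c4ccccc4)(c4ccccc4)Oc23)Oc2cc(OC)c3OC(c4ccccc4)(c4ccccc4)Oc3c12
F2 | step 7 | (2R,3S)-2,3-dihydroxy-1-(5-hydroxy-7-methoxy-2,2-diphenyl-1,3-benzodioxol-4-yl)-3-(7-methoxy-2,2-diphenyl-1,3-benzodioxol-4-yl)propan-1-one | O=C([C@H](O)[C@@H](O)c1ccc(OC)c2OC(c3ccccc3)(c3ccccc3)Oc12)c1c(O)cc(OC)c2OC(c3ccccc3)(c3ccccc3)Oc12
F3 | step 7 | (2R,3R)-3-hydroxy-7-methoxy-2-(7-methoxy-2,2-diphenyl-1,3-benzodioxol-4-yl)-5,6-(diphenylmethylenedioxy)chroman-4-one | COc1ccc([C@H]2Oc3cc(OC)c4OC(c5ccccc5)(c5ccccc5)Oc4c3C(=O)[C@@H]2O)c2OC(c3ccccc3)(c3ccccc3)Oc12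
F4 | step 8 | (2S)-8-methoxy-2-(7-methoxy-2,2-diphenyl-1,3-benzodioxol-4-yl)-6,7-(diphenylmethylenedioxy)-4H-1,3-benzodioxepin-5-one | O=C1CO[C@H](c2ccc(OC)c3OC(c4ccccc4)(c4ccccc4)Oc23)Oc2cc(OC)c3OC(c4ccccc4)(c4ccccc4)Oc3c12
F5 | step 8 | potassium enolate of F4 | [K+].[O-]C1=CO[C@H](c2ccc(OC)c3OC(c4ccccc4)(c4ccccc4)Oc23)Oc2cc(OC)c3OC(c4ccccc4)(c4ccccc4)Oc3c12
F6 | step 8 | potassium (2S,3R)-7-methoxy-2-(7-methoxy-2,2-diphenyl-1,3-benzodioxol-4-yl)-5,6-(diphenylmethylenedioxy)-4-oxochroman-3-olate | COc1ccc([C@@H]2Oc3cc(OC)c4OC(c5ccccc5)(c5ccccc5)Oc4c3C(=O)[C@@H]2[O-])c2OC(c3ccccc3)(c3ccccc3)Oc12.[K+]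
F7 | step 8 | (2S,3R)-3,7-dimethoxy-2-(7-methoxy-2,2-diphenyl-1,3-benzodioxol-4-yl)-5,6-(diphenylmethylenedioxy)chroman-4-one | COc1ccc([C@@H]2Oc3cc(OC)c4OC(c5ccccc5)(c5ccccc5)Oc4c3C(=O)[C@@H]2OC)c2OC(c3ccccc3)(c3ccccc3)Oc12
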